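**Plan**
- Cuts: ring B is opened at C1–C2 and C5–C6 (retro-Diels–Alder, with methanol added back across C2/C5). Before that, the C2–OH is masked as OMe, and the CO2H and the 2′-OH as benzyl derivatives.
- Enabling feature: in ring B the CO2H on C1 sits next to the pentyl on C6, which is the α,β-pair of an oct-2-ynoate. The oxygens on C2 and C4, with CH at C3 and C5, map onto a 1,1,3-trioxygenated buta-1,3-diene.
- The depside bond C4–O–C(=O)–C1′ is cut at the diene stage, where it is the enol ester of 4,4-dimethoxybut-3-en-2-one. That enone falls into acetyl chloride and 1,1-dichloroethene.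
- Forward: ring A comes ready-made from olivetolic acid and is converted to an acid chloride, which O-acylates the enolate. Ring B is then built by cycloaddition and aromatisation, and hydrogenolysis followed by chelation-directed demethylation ends the route.
- Stereochemistry: the target has no stereocentre and no stereogenic double bond, so nothing has to be controlled.

Key step: step 9

Remark: locants C1–C6 refer to ring B (C1 bears CO2H, C6 the pentyl chain) and C1′–C6′ to ring A. All four starting materials are taken as catalogue chemicals.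

**Step 1**
Reactants: 1 acetyl chloride; 2 1,1-dichloroethene
Product: 4 4,4-dichlorobut-3-en-2-one, via 4,4,4-trichlorobutan-2-one 3 (not isolated)
Conditions: AlCl3 (1.1 equiv), CH2Cl2, 0 °C → rt; ice/water; steam distillation
Reagents that add atoms: none
Why: In this AlCl3-promoted Friedel–Crafts-type acylation of an alkene (Kondakov reaction) the acylium ion adds to the CH2 end of 2, chloride capture gives 3, and the acidic α-hydrogens let HCl leave on steam distillation to give the conjugated dichlorovinyl ketone.

**Step 2**
Reactants: 4 4,4-dichlorobut-3-en-2-one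
Product: 6 4,4-dimethoxybut-3-en-2-one, via 4-chloro-4-methoxybut-3-en-2-one 5 (not isolated)
Conditions: NaOMe (2.2 equiv), MeOH, 0 °C → reflux; filtration of the salt; distillation (no aqueous work-up)
Reagents that add atoms: sodium methoxide, [Na+].[O-]C
Why: Two successive conjugate addition–elimination substitutions at the β-carbon of the enone exchange both chlorides for methoxide, which is the standard entry to this acyl ketene acetal.

**Step 3**
Reactants: 7 olivetolic acid (2,4-dihydroxy-6-pentylbenzoic acid)
Product: 9 methyl 2-hydroxy-4-methoxy-6-pentylbenzoate, via methyl olivetolate 8 (not isolated)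
Conditions: MeI (2.1 equiv), K2CO3 (2.2 equiv), DMF, 0 °C → rt
Reagents that add atoms: iodomethane, CI
Why: In this carboxylate alkylation followed by Williamson etherification the 4-OH reacts, whereas the 2-OH is tied up in a hydrogen bond to the ester carbonyl and should stay free when only two equivalents of MeI are offered.

**Step 4**
Reactants: 9 methyl 2-hydroxy-4-methoxy-6-pentylbenzoate
Product: 10 methyl 2-(benzyloxy)-4-methoxy-6-pentylbenzoate
Conditions: BnBr (1.3 equiv), K2CO3, DMF, 60 °C
Reagents that add atoms: benzyl bromide, BrCc1ccccc1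
Why: A Williamson ether synthesis in warm DMF breaks the chelate of the remaining phenol and caps it with a group that hydrogenolysis removes later.

**Step 5**
Reactants: 10 methyl 2-(benzyloxy)-4-methoxy-6-pentylbenzoate
Product: 11 2-(benzyloxy)-4-methoxy-6-pentylbenzoic acid
Conditions: KOH, DMSO/H2O, 90 °C; then cold 1 M HCl
Reagents that add atoms: potassium hydroxide, [K+].[OH-]
Why: Saponification of a doubly ortho-substituted benzoate calls for poorly solvated hydroxide in hot aqueous DMSO, conditions to which the benzyl and methyl ethers are inert.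

**Step 6**
Reactants: 11 2-(benzyloxy)-4-methoxy-6-pentylbenzoic acid
Product: 12 2-(benzyloxy)-4-methoxy-6-pentylbenzoyl chloride
Conditions: (COCl)2 (1.5 equiv), DMF (cat.), CH2Cl2, 0 °C → rt; evaporation with toluene, used crude
Reagents that add atoms: oxalyl chloride, O=C(Cl)C(=O)Cl
Why: DMF-catalysed (Vilsmeier-type) acid chloride formation runs near room temperature with only gaseous by-products and leaves the aryl ethers untouched.

**Step 7**
Reactants: 6 4,4-dimethoxybut-3-en-2-one; 12 2-(benzyloxy)-4-methoxy-6-pentylbenzoyl chloride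
Product: 14 4,4-dimethoxybuta-1,3-dien-2-yl 2-(benzyloxy)-4-methoxy-6-pentylbenzoate, via potassium 4,4-dimethoxybuta-1,3-dien-2-olate 13 (not isolated)
Conditions: KN(SiMe3)2 (1.05 equiv), THF/DMPU, −78 °C; then 12, −78 → −20 °C; pH 7 buffer; Et3N-deactivated silica
Reagents that add atoms: none
Why: This is an enolate O-acylation to an enol ester, in which the methyl group holds the only enolisable hydrogens of 6, so a single cross-conjugated enolate forms, and a dissociated potassium enolate in a dipolar medium should meet the hard, hindered aroyl chloride at oxygen.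

**Step 8**
Reactants: 15 oct-2-ynoic acid
Product: 16 benzyl oct-2-ynoate
Conditions: BnBr (1.1 equiv), KHCO3 (1.2 equiv), DMF, rt
Reagents that add atoms: benzyl bromide, BrCc1ccccc1
Why: SN2 alkylation of the carboxylate with a base as weak as KHCO3 esterifies the acid without alkyne-to-allene isomerisation.

**Step 9**
Reactants: 14 4,4-dimethoxybuta-1,3-dien-2-yl 2-(benzyloxy)-4-methoxy-6-pentylbenzoate; 16 benzyl oct-2-ynoate
Product: 18 benzyl 4-{[2-(benzyloxy)-4-methoxy-6-pentylbenzoyl]oxy}-2-methoxy-6-pentylbenzoate, via cyclohexa-1,4-diene ketal adduct 17 (not isolated)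
Conditions: 16 (4 equiv), BHT (cat.), o-xylene (concentrated), reflux, slow Ar sweep, base-washed glass; then PPTS (cat.), toluene, 60 °C
Reagents that add atoms: none
Why: A thermal, concerted but strongly asynchronous normal-electron-demand [4+2] cycloaddition joins the CH2 terminus of 14 to the pentyl-bearing β-carbon of 16 (C5–C6) and the acetal carbon to the α-carbon (C1–C2), giving the cyclohexa-1,4-diene ketal 17. Adduct 17 then loses one methanol by 1,4-elimination (one C2–OMe and one C5–H), on heating or under the PPTS finish, and becomes benzenoid ring B with the depside ester already in place on C4. The closest known reaction type is the Diels–Alder benzannulation of 1,1-dialkoxy-3-silyloxybuta-1,3-dienes with alk-2-ynoates to give resorcylate esters. Ring B closes intermolecularly in the [4+2] mode as a six-membered carbocycle, four carbons from the diene and two from the alkyne, and no stereocentre arises because C2 of 17 carries two identical methoxy groups and C5 is a CH2. The step needs regioselectivity, which is secured because the two ketene-acetal oxygens and the enol-ester oxygen all raise the HOMO coefficient at the CH2 terminus, and this terminus pairs with the electrophilic β-carbon of the ynoate. It also needs the enol ester to stay in place, which the two ortho substituents of the aroyl group secure by shielding its carbonyl, while the argon sweep carries off methanol before it can add to unreacted ketene acetal.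

**Step 10**
Reactants: 18 benzyl 4-{[2-(benzyloxy)-4-methoxy-6-pentylbenzoyl]oxy}-2-methoxy-6-pentylbenzoate
Product: 19 4-[(2-hydroxy-4-methoxy-6-pentylbenzoyl)oxy]-2-methoxy-6-pentylbenzoic acid (2-O-methylperlatolic acid)
Conditions: H2 (1 atm), 10% Pd/C, EtOAc, rt
Reagents that add atoms: none
Why: Catalytic hydrogenolysis cleaves the benzyl ester and the benzyl ether under neutral conditions that touch neither the aryl ester nor the methyl ethers.

**Step 11**
Reactants: 19 4-[(2-hydroxy-4-methoxy-6-pentylbenzoyl)oxy]-2-methoxy-6-pentylbenzoic acid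
Product: 21 perlatolic acid (2-hydroxy-4-[(2-hydroxy-4-methoxy-6-pentylbenzoyl)oxy]-6-pentylbenzoic acid), via bis-boron chelate 20 (not isolated)
Conditions: BCl3 (1 M in CH2Cl2, 4 equiv), CH2Cl2, −78 → 0 °C; then ice-cold 1 M HCl/THF
Reagents that add atoms: none
Why: In this chelation-controlled ether cleavage, boron bound to the carboxyl oxygen coordinates the ortho C2–OMe in a six-membered chelate and chloride removes that methyl by SN2, whereas the 4′-OMe lies para to its carbonyl, cannot chelate, and should resist BCl3 at or below 0 °C like any simple aryl methyl ether.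

**Compound list**
1 | acetyl chloride | CC(=O)Cl | starting material
2 | 1,1-dichloroethene | C=C(Cl)Cl | starting material
3 | 4,4,4-trichlorobutan-2-one | CC(=O)CC(Cl)(Cl)Cl | intermediate
4 | 4,4-dichlorobut-3-en-2-one | CC(=O)C=C(Cl)Cl | intermediate
5 | 4-chloro-4-methoxybut-3-en-2-one (double-bond geometry not defined) | CC(=O)C=C(Cl)OC | intermediate
6 | 4,4-dimethoxybut-3-en-2-one | CC(=O)C=C(OC)OC | intermediate
7 | olivetolic acid (2,4-dihydroxy-6-pentylbenzoic acid) | CCCCCc1cc(O)cc(O)c1C(=O)O | starting material
8 | methyl olivetolate (methyl 2,4-dihydroxy-6-pentylbenzoate) | CCCCCc1cc(O)cc(O)c1C(=O)OC | intermediate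
9 | methyl 2-hydroxy-4-methoxy-6-pentylbenzoate | CCCCCc1cc(OC)cc(O)c1C(=O)OC | intermediate
10 | methyl 2-(benzyloxy)-4-methoxy-6-pentylbenzoate | CCCCCc1cc(OC)cc(OCc2ccccc2)c1C(=O)OC | intermediate
11 | 2-(benzyloxy)-4-methoxy-6-pentylbenzoic acid | CCCCCc1cc(OC)cc(OCc2ccccc2)c1C(=O)O | intermediate
12 | 2-(benzyloxy)-4-methoxy-6-pentylbenzoyl chloride | CCCCCc1cc(OC)cc(OCc2ccccc2)c1C(=O)Cl | intermediate
13 | potassium 4,4-dimethoxybuta-1,3-dien-2-olate | C=C([O-])C=C(OC)OC.[K+] | intermediate
14 | 4,4-dimethoxybuta-1,3-dien-2-yl 2-(benzyloxy)-4-methoxy-6-pentylbenzoate | C=C(C=C(OC)OC)OC(=O)c1c(OCc2ccccc2)cc(OC)cc1CCCCC | intermediate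
15 | oct-2-ynoic acid | CCCCCC#CC(=O)O | starting material
16 | benzyl oct-2-ynoate | CCCCCC#CC(=O)OCc1ccccc1 | intermediate
17 | benzyl 4-{[2-(benzyloxy)-4-methoxy-6-pentylbenzoyl]oxy}-6,6-dimethoxy-2-pentylcyclohexa-1,4-diene-1-carboxylate | CCCCCC1=C(C(=O)OCc2ccccc2)C(OC)(OC)C=C(OC(=O)c2c(OCc3ccccc3)cc(OC)cc2CCCCC)C1 | intermediate
18 | benzyl 4-{[2-(benzyloxy)-4-methoxy-6-pentylbenzoyl]oxy}-2-methoxy-6-pentylbenzoate | CCCCCc1cc(OC(=O)c2c(OCc3ccccc3)cc(OC)cc2CCCCC)cc(OC)c1C(=O)OCc1ccccc1 | intermediate
19 | 4-[(2-hydroxy-4-methoxy-6-pentylbenzoyl)oxy]-2-methoxy-6-pentylbenzoic acid | CCCCCc1cc(OC(=O)c2c(O)cc(OC)cc2CCCCC)cc(OC)c1C(=O)O | intermediate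
20 | 2-chloro-4-oxo-5-pentyl-4H-1,3,2-benzodioxaborinin-7-yl 2-[(dichloroboranyl)oxy]-4-methoxy-6-pentylbenzoate | CCCCCc1cc(OC(=O)c2c(OB(Cl)Cl)cc(OC)cc2CCCCC)cc2OB(Cl)OC(=O)c12 | intermediate
21 | perlatolic acid | CCCCCc1cc(OC(=O)c2c(O)cc(OC)cc2CCCCC)cc(O)c1C(=O)O | target

**Step count**
- Total step count: 11.
- Longest linear sequence: 8 steps (3, 4, 5, 6, 7, 9, 10, 11) from olivetolic acid.

**Steps most likely to fail**

1. **Step 9.**
   - Risk: the acyloxy group lowers the diene HOMO compared with a silyloxy group. The cycloaddition to the internal, alkyl-substituted ynoate may therefore be too slow, and thermal decay of the ketene acetal (oligomerisation, addition of liberated methanol) may overtake it.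
   - Fallback, setting out from 6, 16 and 11 and returning at 18: the aroyl group is attached after the benzannulation instead of before it.
   - Enone 6 is silylated (tBuMe2SiOTf, Et3N, Et2O, 0 °C) to tert-butyl[(4,4-dimethoxybuta-1,3-dien-2-yl)oxy]dimethylsilane F1, a more electron-rich diene of a well-established class.
   - Heating F1 with 16 and loss of methanol should give benzyl 4-[(tert-butyldimethylsilyl)oxy]-2-methoxy-6-pentylbenzoate F2.
   - Bu4NF/AcOH in THF then frees benzyl 4-hydroxy-2-methoxy-6-pentylbenzoate F3, whose only phenol is the C4–OH.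
   - Mixed-anhydride esterification of F3 with acid 11 ((CF3CO)2O, toluene, rt) leads to 18. The same two ring bonds are formed, and no selective phenol acylation is needed.

2. **Step 7.**
   - Risk: acylation at carbon instead of oxygen, self-condensation of the enolate while the hindered chloride reacts slowly, or hydrolysis of the ketene acetal during isolation.
   - Fallback, setting out from 6 and 12 and returning at 14: the metal enolate is replaced by a silyl enol ether and an acyl fluoride.
   - Enone 6 is converted (Me3SiCl, Et3N, ZnCl2 cat., Et2O, 40 °C) into [(4,4-dimethoxybuta-1,3-dien-2-yl)oxy]trimethylsilane F4.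
   - Chloride 12 is converted by halide exchange (KF, 18-crown-6 cat., MeCN) into 2-(benzyloxy)-4-methoxy-6-pentylbenzoyl fluoride F5.
   - F4 and F5 are combined with a catalytic amount of anhydrous Bu4NF in THF. The ammonium enolate formed in small concentration acylates at oxygen, Si–F bond formation drives the turnover, and 14 can be obtained by evaporation without aqueous contact.

3. **Step 11.**
   - Risk: loss of chemoselectivity, that is, onset of 4′-O-demethylation, acyl–oxygen fission of the boron-activated depside ester, or decarboxylation during the acidic work-up.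
   - Fallback, setting out from 4, 12 and 16 and returning at 21: the C2 oxygen is carried as a benzyl ether, so that no Lewis acid is needed at the end.
   - Dichloroenone 4 and NaOCH2Ph (2.1 equiv, THF, 0 °C) should give 4,4-bis(benzyloxy)but-3-en-2-one F6.
   - Enolate O-acylation of F6 with 12 under the conditions of step 7 gives 4,4-bis(benzyloxy)buta-1,3-dien-2-yl 2-(benzyloxy)-4-methoxy-6-pentylbenzoate F7.
   - Cycloaddition of F7 with 16 and loss of benzyl alcohol gives benzyl 2-(benzyloxy)-4-{[2-(benzyloxy)-4-methoxy-6-pentylbenzoyl]oxy}-6-pentylbenzoate F8. This is run at the lowest workable temperature, because benzyl ketene acetals can rearrange on strong heating.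
   - H2, 10% Pd/C, EtOAc removes all three benzyl groups at once and gives 21.

**Further compounds**
F1 | step 9 | tert-butyl[(4,4-dimethoxybuta-1,3-dien-2-yl)oxy]dimethylsilane | C=C(C=C(OC)OC)O[Si](C)(C)C(C)(C)C
F2 | step 9 | benzyl 4-[(tert-butyldimethylsilyl)oxy]-2-methoxy-6-pentylbenzoate | CCCCCc1cc(O[Si](C)(C)C(C)(C)C)cc(OC)c1C(=O)OCc1ccccc1
F3 | step 9 | benzyl 4-hydroxy-2-methoxy-6-pentylbenzoate | CCCCCc1cc(O)cc(OC)c1C(=O)OCc1ccccc1
F4 | step 7 | [(4,4-dimethoxybuta-1,3-dien-2-yl)oxy]trimethylsilane | C=C(C=C(OC)OC)O[Si](C)(C)C
F5 | step 7 | 2-(benzyloxy)-4-methoxy-6-pentylbenzoyl fluoride | CCCCCc1cc(OC)cc(OCc2ccccc2)c1C(=O)F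
F6 | step 11 | 4,4-bis(benzyloxy)but-3-en-2-one | CC(=O)C=C(OCc1ccccc1)OCc1ccccc1
F7 | step 11 | 4,4-bis(benzyloxy)buta-1,3-dien-2-yl 2-(benzyloxy)-4-methoxy-6-pentylbenzoate | C=C(C=C(OCc1ccccc1)OCc1ccccc1)OC(=O)c1c(OCc2ccccc2)cc(OC)cc1CCCCC
F8 | step 11 | benzyl 2-(benzyloxy)-4-{[2-(benzyloxy)-4-methoxy-6-pentylbenzoyl]oxy}-6-pentylbenzoate | CCCCCc1cc(OC(=O)c2c(OCc3ccccc3)cc(OC)cc2CCCCC)cc(OCc2ccccc2)c1C(=O)OCc1ccccc1
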